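(The rate constants are invented; the result is computed.)

Which flask keeps its product as G, and which lets it pass on to E? Solid Q dissolves to J, J turns D into G and Z, and G turns into E.

| flask | D | Q | temperature | time |
|---|---|---|---|---|
| Thursday's | 0.010 M | 0.0110 M | −5 °C | 2.5 h |
| Sunday's | 0.010 M | 0.0110 M | 20 °C | 2.5 h |
| Tuesday's | 0.010 M | 0.0110 M | 45 °C | 2.5 h |
| Monday's | 0.010 M | 0.0110 M | −30 °C | 2.5 h |

    D + J ⇌ G + Z (K1 = 0.18, k1 = 23 /M/min, Ea1 = 49.0 kJ/mol, ΔH1 = −44.0 kJ/mol)
    Q ⇌ J, rate k2*(cs2 - [J]) while solid is left; crystals form when [J] > cs2 (cs2 = 7.9 mM, k2 = 0.086 /min)
    G ⇌ E (K3 = 0.30, k3 = 0.14 /min, Ea3 = 84.0 kJ/mol, ΔH3 = −30.0 kJ/mol)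
    (constants at 20 °C)

- given per volume of solution although it is solid: Q
- constants are those at 20 °C; use the activation energies and enthalpies for any other temperature
- at the start none of Q is in solution

1. which flask leads in share of G in all that became G or E ("all alike" within 1.5 percentage points) (Thursday's / Sunday's / Tuesday's / Monday's / all alike)
2. share of G in all that became G or E, Thursday's
3. share of G in all that became G or E, Sunday's
4. share of G in all that became G or E, Tuesday's
5. share of G in all that became G or E, Monday's

Follow Monday's, at −30 °C, in slow motion. In the first instants there is no J, so dissolving starts the flask, with a half-life of 8.06 min for [J] climbing toward 7.9 mM. The charge of Q, 0.0110 M, is larger than that solubility, so in Monday's solid lies in the flask at first.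

In the middle, I take [J] as held near its ceiling and [D] as near its charge, so that G grows in Monday's at a roughly steady pace. Step 1 leans toward G there, with K = 7.37.

What is about to matter is the passage from G to E. Equilibrium in Monday's pulls hard toward E, with K = 3.77, which leaves G a share of just 21.0%. But the relaxation half-life of G and E, both ways together, is 78.0 h, far longer than the 2.5 h run. So Monday's share follows the clock (kinetic control), not the equilibrium (thermodynamic control).

The useful quantity is therefore the leak, the forward rate constant from G to E, which is the relaxation rate times K/(1+K): 0.00702 /h. With steady making, the average G has aged half the run, so the fraction gone to E is the leak times that age, 0.878%. My figure for Monday's is a G share of 99.1%.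

In Sunday's the picture turns round. The relaxation half-life of G and E is 1.14 min, far shorter than the run, so I take the equilibrium share, 76.9%. For Tuesday's I take the equilibrium share too, and K = 0.114 gives 89.8%. Thursday's lies between the two regimes, and I give no figure for it.

The forecast says 64% for Thursday's, 77% for Sunday's, 89.7% for Tuesday's and 99.2% for Monday's, with Monday's leading, on the ground that in the cold step 3 "is practically frozen and almost all product stays as G". Against the forecast's 99.2% I hold 99.1% for Monday's, and the forecast commits on Thursday's, where I did not.

The simulation gives 64.5% for Thursday's, 76.9% for Sunday's, 89.8% for Tuesday's and 99.1% for Monday's, so Monday's leads, as forecast. In Monday's the pair D + J and G + Z relaxes with a half-life of 2.04 h at the asked time, shorter than the 78.0 h of G and E, and E holds 0.900% of what became G or E. Read at 10 h, Monday's flask has a leak times half that time of 3.51%, and E stands there at 4.56% of what became G or E.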